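Readings and results were computed with constants of no real substance, and the scatter is random.

1. A percentage point of the substrate charged is our unit, and a reading scatters by 0.5 percentage points.

| flask | substrate | reagent | free catalyst | remark | time |
|---|---|---|---|---|---|
| dawn | 0.80 M | 0.073 M | 44 mM | run made earlier |  |
| spring | 0.80 M | 0.24 M | 44 mM | run made earlier |  |
| midnight | 0.80 M | 0.53 M | 44 mM | run made earlier |  |
| Thursday's | 0.80 M | 0.100 M | 44 mM |  | 4.0 min |
| Saturday's | 0.80 M | 0.150 M | 44 mM |  | 4.0 min |
| Friday's | 0.80 M | 0.200 M | 44 mM |  | 4.0 min |
| Wednesday's | 0.80 M | 0.300 M | 44 mM |  | 4.0 min |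
| Tuesday's | 0.80 M | 0.500 M | 44 mM |  | 4.0 min |

- dawn (time / min: target / %, isomer of the product / %): 0.250: 7.2, 1.0; 0.417: 7.7, 1.8; 0.833: 7.1, 1.8; 1.33: 7.0, 1.6; 3.00: 7.0, 1.6
- spring (time / min: target / %, isomer of the product / %): 0.500: 25.0, 5.4; 1.00: 24.4, 4.8; 1.50: 24.8, 5.0; 2.50: 24.5, 4.8; 3.00: 25.3, 5.4
- midnight (time / min: target / %, isomer of the product / %): 0.250: 58.8, 6.8; 0.667: 55.0, 10.6; 1.33: 55.5, 10.6; 2.00: 55.9, 11.2; 3.00: 55.1, 11.1

(each reading ± 0.5 percentage points)

* share of target in all that became target or isomer of the product for Thursday's, Saturday's, Friday's, Wednesday's, Tuesday's, in this order
* how that number moves from the first to the last of them (falls, then rises / falls all the way / rises all the way / hardly changes / rises, then falls)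

- the share counts what is present at the end, not what went on to other products
- "hardly changes" means that all values lie within two and a half points (for a concentration: within two and a half percent of the largest)

2. Isomer of the product is the smaller part of what formed in the last readings of the earlier runs, so we reckon it as a correction. The isomer fraction, isomer over target plus isomer, is one dimensionless number, and the asked share is one minus it.

3. In the midnight run, between 0.250 min and 0.667 min, target loses 3.8 points while isomer gains 3.8 points, and after that the readings of the pair show no trend beyond their scatter. We therefore read the late ratio as an equilibrium, which is thermodynamic control.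

4. The late readings give an isomer fraction of 19.2% in the dawn run (from 0.833 min), 17.0% in the spring run and 16.4% in the midnight run (from 0.667 min).

5. Is one number enough? The dawn and midnight values differ by 2.8 points, but the dawn run's small amounts carry an uncertainty of about 3.3 points, which is more than that difference. So we pool the readings, and the isomer fraction is 16.8%. Our own reckoning for each new flask is a share of 83.2%.

6. The forecast gives 83.3% at each point, and its answer for the row is hardly changes. Its value stands 0.100 points above ours, a gap that is less than the scatter. Its ground: “This points to target and isomer interconverting to equilibrium, not to kinetic selectivity.”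

7. The flasks give 83.3%, 83.3%, 83.3%, 83.3% and 83.3%, so the row hardly changes.

    target ⇌ isomer of the product (K = 0.200, k = 0.0150 /s)
    catalyst intermediate B → free catalyst + target (k = 2.80 /s)
    substrate + free catalyst → catalyst intermediate A (k = 16.0 /M/s)
    reagent + catalyst intermediate A ⇌ catalyst intermediate B (K = 90.0 /M, k = 78.0 /M/s)
    free catalyst + target → spent catalyst (k = 0.0400 /M/s)

In Thursday's flask the forward step from target to isomer has a half-life of 0.77 min, short against the run's 4.0 min and shorter than the 6.6 min of the path to spent catalyst, and at 0.0112 min it uses target 75 times as fast as that path. Our isomer fraction, applied to Thursday's target plus isomer, gives 2.10% of isomer against the 2.08% that stands there. Applied to Tuesday's, it gives 10.5%, and Tuesday's flask holds 10.4%.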